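**Retrosynthetic overview**
1. Isodojaponin D ⇐ C16 α‑methylenation and hydrogenation/debenzylation of a bicyclo[3.2.1]octenone, itself made by Pd(II) enol‑silane/olefin cyclization (C13–C16, ring D).
2. That 8‑acetyl cyclohexene ⇐ Diels–Alder of buta‑1,3‑diene with a spiro 3‑acetyl‑5,6‑dihydropyran‑2‑one (ring C; sets C8 and C9, leaves the olefin at C12=C13).
3. Dienophile ⇐ acetoacetylation and intramolecular Knoevenagel condensation on a C10 hydroxymethyl/formyl cyclohexane (δ‑lactone ring).
4. Ring A ⇐ (S)‑carvone: reductive alkylation (C4), aldol plus Mukaiyama formylation (C10), Criegee rearrangement (isopropenyl → C1‑OAc), methylenation/hydroboration (C5–C6).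
5. Ring order: A (bought) → lactone → C (cycloaddition) → D.

Assumption: ent‑kaurane numbering is used for locants (ring A = C1–C5, C10; lactone C20–O–C7(=O)–C8; ring C = C8, C9, C11–C14; bridge C15–C16=C17). Steps 3 and 9 are run as one‑pot, two‑stage operations.

**Step 1**
Reactants: 1, (S)‑(+)‑carvone
Product: 2, (2S,5S)‑2‑[(benzyloxy)methyl]‑2‑methyl‑5‑(prop‑1‑en‑2‑yl)cyclohexan‑1‑one (BnOCH2 cis to isopropenyl)
Conditions: Li, NH3(l)/THF, t‑BuOH (1 equiv), −78 °C; isoprene; NH3 removed; BOMCl, THF, −78 → 0 °C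
Reagents that add atoms: benzyl chloromethyl ether, ClCOCc1ccccc1
Why: Dissolving‑metal reduction gives the regiodefined lithium enolate, which is C‑alkylated (reductive alkylation) axially through a chair‑like transition state with the isopropenyl group equatorial, so C19 ends up cis to the isopropenyl group (later O1).

**Step 2**
Reactants: 2
Product: 3, (2S,5S)‑2‑[(benzyloxy)methyl]‑6‑(hydroxymethyl)‑2‑methyl‑5‑(prop‑1‑en‑2‑yl)cyclohexan‑1‑one (mixture at C6 of the ring, i.e. C10)
Conditions: LDA, THF, −78 °C; CH2O (gas, from cracked paraformaldehyde), −78 °C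
Reagents that add atoms: formaldehyde, C=O
Why: C10 is the only enolisable position, so the lithium enolate undergoes a crossed aldol with monomeric formaldehyde to install C20; the C10 configuration is irrelevant because it is re‑planarised in step 3.

**Step 3**
Reactants: 3
Product: 4, (2S,5R,6R)‑2‑[(benzyloxy)methyl]‑6‑{[(tert‑butyldimethylsilyl)oxy]methyl}‑6‑(dimethoxymethyl)‑2‑methyl‑5‑(prop‑1‑en‑2‑yl)cyclohexan‑1‑one (CH(OMe)2 trans, CH2OTBS cis to isopropenyl)
Conditions: TBSOTf (2.5 equiv), i‑Pr2NEt, CH2Cl2, 0 °C → rt; then HC(OMe)3, TMSOTf, −78 → −20 °C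
Reagents that add atoms: TBSOTf, CC(C)(C)[Si](C)(C)OS(=O)(=O)C(F)(F)F; trimethyl orthoformate, COC(OC)OC
Why: Soft enolisation silylates both the hydroxyl and the ketone, and the tetrasubstituted enol silane adds to the dimethoxycarbenium ion (Mukaiyama‑type orthoformate alkylation) anti to the adjacent isopropenyl group, which sets the C10 quaternary centre with C9 trans and C20 cis to the future O1.

**Step 4**
Reactants: 4
Product: 5, 4‑[(benzyloxy)methyl]‑2‑{[(tert‑butyldimethylsilyl)oxy]methyl}‑2‑(dimethoxymethyl)‑4‑methyl‑3‑oxocyclohexyl acetate (OAc in place of isopropenyl, same configuration)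
Conditions: O3, CH2Cl2/MeOH, −78 °C; then Ac2O, Et3N, DMAP, 0 °C → rt
Reagents that add atoms: ozone, [O-][O+]=O (ester O); methanol, CO (carbonyl O). The acetyl C2 unit is the old isopropenyl C–CH3; Ac2O only activates the hydroperoxide.
Why: Ozonolysis in methanol gives the α‑methoxy hydroperoxide, whose peracetate undergoes Criegee rearrangement with migration of C1 to oxygen, converting isopropenyl into acetate with retention at C1; the ketone has no α‑H and the ethers and acetal are inert.

**Step 5**
Reactants: 5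
Product: 6, the 3‑methylidene analogue of 5 (C5=C6H2 exocyclic olefin)
Conditions: Zn, CH2Br2, TiCl4 (Lombardo reagent), THF/CH2Cl2, 0 °C → rt
Reagents that add atoms: dibromomethane, BrCBr
Why: Takai–Lombardo Zn/Ti methylenation is non‑basic, small enough for a ketone flanked by two quaternary carbons, and leaves the acetate, acetal, silyl ether and benzyl ether untouched.

**Step 6**
Reactants: 6
Product: 7, 4‑[(benzyloxy)methyl]‑2‑{[(tert‑butyldimethylsilyl)oxy]methyl}‑2‑(dimethoxymethyl)‑3‑(hydroxymethyl)‑4‑methylcyclohexyl acetate (OAc, CH2OTBS, CH2OH and CH2OBn all on one face)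
Conditions: BH3·THF, 0 °C → rt; then 30% H2O2, aq. NaOAc
Reagents that add atoms: hydrogen peroxide, OO
Why: Anti‑Markovnikov hydroboration–oxidation in which borane delivers H to C5 from the face opposite the two axial CH2O groups on C4 and C10, so C6 becomes equatorial and cis to C19 and C20 (sets C5).

**Step 7**
Reactants: 7
Product: 8, the C6 acetate of 7 (C1,C6‑diacetate)
Conditions: Ac2O, pyridine, DMAP, CH2Cl2, rt
Reagents that add atoms: acetic anhydride, CC(=O)OC(C)=O
Why: DMAP‑catalysed acylation of the only free hydroxyl.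

**Step 8**
Reactants: 8
Product: 9, 3‑(acetoxymethyl)‑4‑[(benzyloxy)methyl]‑2‑formyl‑2‑(hydroxymethyl)‑4‑methylcyclohexyl acetate (C10 bears C9HO and C20H2OH)
Conditions: 2 M HCl, THF, rt
Reagents that add atoms: water, O (aldehyde oxygen)
Why: Aqueous acid hydrolyses the dimethyl acetal and cleaves the primary TBS ether in one operation, while the acetates and the benzyl ether survive.

**Step 9**
Reactants: 9; 10, 2,2,6‑trimethyl‑4H‑1,3‑dioxin‑4‑one
Product: 11, [7‑acetoxy‑4‑acetyl‑10‑[(benzyloxy)methyl]‑10‑methyl‑3‑oxo‑2‑oxaspiro[5.5]undec‑4‑en‑11‑yl]methyl acetate (spiro 3‑acetyl‑5,6‑dihydropyran‑2‑one; C8=C9 olefin)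
Conditions: 10 (1.5 equiv), toluene, 110 °C; then piperidine/AcOH (cat.), 4 Å MS, rt
Reagents that add atoms: none besides 10 (its acetylketene unit, CC(=O)C=C=O, is transferred; acetone and water are lost)
Why: Thermolysis of 10 releases acetylketene, which acylates the free C20‑OH, and the resulting acetoacetate closes onto the neighbouring aldehyde by intramolecular Knoevenagel condensation to give the doubly activated alkylidene lactone.

**Step 10**
Reactants: 11; 12, buta‑1,3‑diene
Product: 13, Diels–Alder adduct: cis‑fused cyclohexene on the δ‑lactone, 8‑acetyl, Δ12(13), C1/C6 diacetate, 19‑OBn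
Conditions: 12 (excess), ZnCl2, CH2Cl2, 0 °C → rt, sealed tube
Reagents that add atoms: none besides 12
Why: Lewis‑acid‑catalysed Diels–Alder of a chelating alkylidene β‑keto lactone, in which suprafacial addition fixes the cis C8/C9 fusion and the diene approaches C9 gauche to the smaller O1 branch and anti to the bulkier C5 branch (CH2OAc next to quaternary C4), setting C8 and C9.

**Step 11**
Reactants: 13
Product: 14, trimethylsilyl enol ether of the C15 methyl ketone (C15(OTMS)=C16H2)
Conditions: TMSOTf, Et3N, CH2Cl2, 0 °C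
Reagents that add atoms: TMSOTf, C[Si](C)(C)OS(=O)(=O)C(F)(F)F
Why: The C16 methyl is the only enolisable position of the ketone (C8 is quaternary), so soft enolisation gives a single enol silane without touching the esters.

**Step 12**
Reactants: 14
Product: 15, 1,6‑diacetoxy‑19‑(benzyloxy)‑15‑oxo‑17‑nor‑6,7‑seco‑ent‑kaur‑11‑en‑7,20‑olide (bicyclo[3.2.1]octenone)
Conditions: Pd(OAc)2 (1.1 equiv), MeCN, rt
Reagents that add atoms: none
Why: Kende/Saegusa‑type Pd(II) cycloalkenylation, in which the Pd enolate has no β‑H to dehydrogenate and instead inserts the ring olefin in the five‑membered‑ring mode from the only face the C8 tether can reach (setting C13), then β‑hydride eliminates to the Δ11 olefin.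

**Step 13**
Reactants: 15
Product: 16, 1,6‑diacetoxy‑19‑hydroxy‑15‑oxo‑17‑nor‑6,7‑seco‑ent‑kauran‑7,20‑olide
Conditions: H2 (1 atm), 10% Pd/C, EtOAc, rt
Reagents that add atoms: none (hydrogen only)
Why: Heterogeneous hydrogenation saturates the disubstituted olefin and hydrogenolyses the benzyl ether in the same operation; ketone, lactone and acetates are inert.

**Step 14**
Reactants: 16
Product: 17, Isodojaponin D
Conditions: (CH2O)n, N‑methylanilinium trifluoroacetate, THF, reflux
Reagents that add atoms: formaldehyde (paraformaldehyde), C=O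
Why: Acid‑mediated Mannich condensation/elimination (α‑methylenation) at C16, the only enolisable carbon, under mildly acidic conditions that tolerate the free C19‑OH, both acetates and the lactone.

**Compound list**
1 | (S)‑(+)‑carvone | CC1=CC[C@@H](CC1=O)C(C)=C | starting material
2 | (2S,5S)‑2‑[(benzyloxy)methyl]‑2‑methyl‑5‑(prop‑1‑en‑2‑yl)cyclohexan‑1‑one | C1[C@@H](C(C)=C)CC[C@@](C)(COCc2ccccc2)C1=O | intermediate
3 | 6‑hydroxymethyl derivative of 2 (C10 epimers) | OCC1[C@@H](C(C)=C)CC[C@@](C)(COCc2ccccc2)C1=O | intermediate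
4 | (2S,5R,6R)‑2‑(BnOCH2)‑6‑(TBSOCH2)‑6‑(dimethoxymethyl)‑2‑methyl‑5‑isopropenylcyclohexanone | COC(OC)[C@]1(CO[Si](C)(C)C(C)(C)C)[C@@H](C(C)=C)CC[C@@](C)(COCc2ccccc2)C1=O | intermediate
5 | C1 acetate (isopropenyl → OAc, retention) | COC(OC)[C@]1(CO[Si](C)(C)C(C)(C)C)[C@@H](OC(C)=O)CC[C@@](C)(COCc2ccccc2)C1=O | intermediate
6 | C5 exo‑methylene compound | COC(OC)[C@]1(CO[Si](C)(C)C(C)(C)C)[C@@H](OC(C)=O)CC[C@@](C)(COCc2ccccc2)C1=C | intermediate
7 | C6 primary alcohol | COC(OC)[C@]1(CO[Si](C)(C)C(C)(C)C)[C@@H](OC(C)=O)CC[C@@](C)(COCc2ccccc2)[C@H]1CO | intermediate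
8 | C1,C6‑diacetate | COC(OC)[C@]1(CO[Si](C)(C)C(C)(C)C)[C@@H](OC(C)=O)CC[C@@](C)(COCc2ccccc2)[C@H]1COC(C)=O | intermediate
9 | C10 formyl/hydroxymethyl diacetate | O=C[C@]1(CO)[C@@H](OC(C)=O)CC[C@@](C)(COCc2ccccc2)[C@H]1COC(C)=O | intermediate
10 | 2,2,6‑trimethyl‑4H‑1,3‑dioxin‑4‑one | CC1=CC(=O)OC(C)(C)O1 | starting material
11 | spiro 3‑acetyl‑5,6‑dihydropyran‑2‑one dienophile | CC(=O)C3=C[C@]1(COC3=O)[C@@H](OC(C)=O)CC[C@@](C)(COCc2ccccc2)[C@H]1COC(C)=O | intermediate
12 | buta‑1,3‑diene | C=CC=C | starting material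
13 | Diels–Alder adduct (8‑acetyl, Δ12) | CC(=O)[C@]23CC=CC[C@H]2[C@]1(COC3=O)[C@@H](OC(C)=O)CC[C@@](C)(COCc4ccccc4)[C@H]1COC(C)=O | intermediate
14 | TMS enol ether of 13 | C=C(O[Si](C)(C)C)[C@]23CC=CC[C@H]2[C@]1(COC3=O)[C@@H](OC(C)=O)CC[C@@](C)(COCc4ccccc4)[C@H]1COC(C)=O | intermediate
15 | 19‑O‑benzyl‑17‑nor‑15‑oxo‑Δ11 tetracycle | C1C(=O)[C@]23C[C@H]1C=C[C@H]2[C@]1(COC3=O)[C@@H](OC(C)=O)CC[C@@](C)(COCc4ccccc4)[C@H]1COC(C)=O | intermediate
16 | 17‑nor‑15‑ketone, 19‑OH | C1C(=O)[C@]23C[C@H]1CC[C@H]2[C@]1(COC3=O)[C@@H](OC(C)=O)CC[C@@](C)(CO)[C@H]1COC(C)=O | intermediate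
17 | Isodojaponin D | C=C1C(=O)[C@]23C[C@H]1CC[C@H]2[C@]1(COC3=O)[C@@H](OC(C)=O)CC[C@@](C)(CO)[C@H]1COC(C)=O | target

**Totals**
Total steps: 14. Longest linear sequence: 14 steps from (S)‑carvone; the route is fully linear, with 10 and 12 as commercial partners.

**Three steps most likely to fail**
- **Step 10 (Diels–Alder).** The dienophile's β‑carbon is neopentyl, and face selectivity rests only on OAc (C1 side) being smaller than CH2OAc/quaternary C4 (C5 side). Fallback: make the cycloaddition intramolecular from the required face. Leave O1 as a free hydroxyl, attach a buta‑1,3‑dien‑2‑yl(dimethyl)silyl ether (temporary silicon tether), run the intramolecular Diels–Alder, then remove silicon from the resulting C12 vinylsilane with TBAF (protodesilylation keeps the C12=C13 olefin) and acetylate O1.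
- **Step 5 (methylenation of the doubly α‑quaternary ketone).** The ketone may be too hindered, and the acetal may not tolerate the Ti reagent. Fallback: introduce C6 as a nucleophile on ketone 4 before the Criegee step. Corey–Chaykovsky epoxidation (Me3S+ I−/KHMDS), Lewis‑acid Meinwald rearrangement to the equatorial C6 aldehyde, and NaBH4 reduction; the Criegee step then acetylates C6‑OH and forms C1‑OAc in one pot.
- **Step 12 (Pd(II) cyclization onto an internal ring olefin).** The reaction may be slow, or may close the six‑membered (bicyclo[2.2.2]) ring instead. Fallback: switch to a polar closure with fixed regiochemistry. Epoxidize C12=C13 of 13 on the face opposite the acetyl group, open the epoxide at C13 with the C16 ketone enolate (5‑exo‑tet, trans‑diaxial), and remove the resulting C12‑OH by Barton–McCombie deoxygenation.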